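**Retrosynthetic overview**

1. Numbering: tetralin C1 (CHMe), C2, C3, C4 (CH with the chain), C4a, C5–C8, C8a; chain C11 (CHMe), C12–C14, C15 (CHMe), C16 (CH2OH). The feature the plan rests on: ring B (C1–C4, C4a, C8a) with its trans C1 methyl and C4 branch is the p-menthane skeleton of (R)-carvone with the carbonyl at C8a, so only the arene carbons C5–C8 are missing.
2. Benzene ring: cut at C4a–C5 and C8–C8a into the kinetic silyl enol ether of the ring-B ketone and a 3-benzyloxy-4-methoxy-2-pyrone-5-carboxylate (inverse-demand Diels–Alder, then loss of CO2 and of silanol).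
3. Chain: cut at C12–C13 into a C12 pinacol boronate (C11 set by ligand-controlled copper hydride hydroboration of the isopropenyl group of ketal-protected trans-dihydrocarvone) and a Roche-ester-derived alkenyl iodide (C15), joined by Zweifel olefination and hydrogenated.
4. Pyrone: from dimethyl acetonedicarboxylate by diazo transfer, O–H insertion of benzyl alcohol, formylation–lactonisation and O-methylation.
5. Ring order: ring B is taken intact from carvone, the pyrone ring is made separately, the benzene ring is formed in the penultimate step; one hydrogenolysis removes both benzyl ethers.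

Key step: step 15

Assumption: DTBM-SEGPHOS is used as the ligand antipode whose copper hydride adds to the isopropenyl face that gives the 11S boronate; that antipode is assigned by a test reaction.

**Route**

Step 1
Reactants: 1 (R)-carvone
Product: 3 (2R,5R)-2-methyl-5-(prop-1-en-2-yl)cyclohexan-1-one (trans-dihydrocarvone), via lithium enolate 2 (not isolated)
Conditions: LiBH(s-Bu)3, THF, −78 °C; then aq. NH4Cl, −78 °C → rt; chromatography to remove any cis isomer
Reagents that add atoms: none
Why: Conjugate reduction of the enone by the hindered trialkylborohydride gives enolate 2, and kinetic axial protonation at C1 should place the methyl group equatorial and trans to the isopropenyl group, while C4 comes unchanged from carvone.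

Step 2
Reactants: 3 trans-dihydrocarvone
Product: 4 (6R,9R)-6-methyl-9-(prop-1-en-2-yl)-1,4-dioxaspiro[4.5]decane
Conditions: (Me3SiOCH2)2, Me3SiOTf (cat.), CH2Cl2, −78 → −20 °C; pyridine quench
Reagents that add atoms: 1,2-bis(trimethylsilyloxy)ethane, C[Si](C)(C)OCCO[Si](C)(C)C
Why: Noyori ketalisation at low temperature should mask the ketone without enolisation, so C1 is not epimerised and the isopropenyl double bond does not migrate.

Step 3
Reactants: 4 dioxolane of trans-dihydrocarvone
Product: 5 2-{(2S)-2-[(6R,9R)-6-methyl-1,4-dioxaspiro[4.5]decan-9-yl]propyl}-4,4,5,5-tetramethyl-1,3,2-dioxaborolane (C12 boronate, 11S)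
Conditions: CuCl (cat.), DTBM-SEGPHOS (cat., in the antipode that leads to the 11S boronate), NaOt-Bu (cat.), HBpin, THF, rt
Reagents that add atoms: pinacolborane, [H]B1OC(C)(C)C(C)(C)O1
Why: Ligand-controlled copper hydride hydroboration of a 1,1-disubstituted alkene places H on C11 and boron on C12, and because the two ring methylene arms that flank C4 are nearly alike the substrate should exert little bias, so the ligand alone selects the alkene face and sets 11S.

Step 4
Reactants: 6 methyl (R)-3-hydroxy-2-methylpropanoate (Roche ester)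
Product: 7 methyl (R)-3-(benzyloxy)-2-methylpropanoate
Conditions: BnOC(=NH)CCl3, TfOH (cat.), CH2Cl2/cyclohexane, 0 °C → rt
Reagents that add atoms: benzyl 2,2,2-trichloroacetimidate, N=C(OCc1ccccc1)C(Cl)(Cl)Cl
Why: Acid-catalysed O-benzylation with the trichloroacetimidate avoids base, so the α-stereocentre (future C15) should stay intact.

Step 5
Reactants: 7 methyl (R)-3-(benzyloxy)-2-methylpropanoate
Product: 9 (R)-3-(benzyloxy)-2-methylpropanal, via aluminium hemiacetal 8 (not isolated)
Conditions: i-Bu2AlH, CH2Cl2, −78 °C; then MeOH, aq. potassium sodium tartrate; used at once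
Reagents that add atoms: none
Why: Partial reduction of the ester at −78 °C stops at the tetrahedral aluminium hemiacetal 8, which collapses to the aldehyde only on work-up, and immediate use should prevent α-epimerisation.

Step 6
Reactants: 9 (R)-3-(benzyloxy)-2-methylpropanal
Product: 10 benzyl (2S,3E)-4-iodo-2-methylbut-3-en-1-yl ether
Conditions: CrCl2, CHI3, THF, 0 °C → rt
Reagents that add atoms: iodoform, IC(I)I
Why: Takai olefination with the geminal dichromium species formed from iodoform and divalent chromium should give the (E)-alkenyl iodide (C13=C14) under non-basic conditions that leave C15 untouched.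

Step 7
Reactants: 5 C12 pinacol boronate and 10 (E)-alkenyl iodide
Product: 14 (6R,9R)-9-[(2S,4Z,6S)-7-(benzyloxy)-6-methylhept-4-en-2-yl]-6-methyl-1,4-dioxaspiro[4.5]decane, via alkenyllithium 11 (not isolated), via lithium boronate 12 (not isolated), via iodoboronate 13 (not isolated)
Conditions: 10, t-BuLi (2 equiv per iodide), Et2O, −78 °C; 5, THF, −78 °C; I2, MeOH, −78 °C; NaOMe, MeOH, −78 °C → rt
Reagents that add atoms: none
Why: Zweifel olefination, in which iodine–lithium exchange gives 11, addition to boron gives boronate 12, iodination triggers 1,2-migration of C12 from boron to C13 to give 13, and methoxide-induced anti elimination should give the Z alkene, with C11 and C15 as spectators.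

Step 8
Reactants: 14 Z alkene
Product: 15 (6R,9R)-9-[(2S,6S)-7-(benzyloxy)-6-methylheptan-2-yl]-6-methyl-1,4-dioxaspiro[4.5]decane
Conditions: H2 (1 atm), RhCl(PPh3)3 (cat.), benzene/EtOH, rt
Reagents that add atoms: none
Why: Homogeneous hydrogenation with the rhodium phosphine complex should saturate the cis-disubstituted alkene without double-bond migration towards C15 and without hydrogenolysis of the benzyl ether.

Step 9
Reactants: 15 saturated dioxolane
Product: 16 (2R,5R)-5-[(2S,6S)-7-(benzyloxy)-6-methylheptan-2-yl]-2-methylcyclohexan-1-one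
Conditions: PPTS, acetone/H2O, 55 °C
Reagents that add atoms: water, O
Why: Mild acid-catalysed ketal hydrolysis should release the ketone while the benzyl ether is inert, and since the trans ketone is the thermodynamically preferred C1 epimer the brief exposure to acid does not put C1 at risk.

Step 10
Reactants: 16 side-chain-extended trans ketone
Product: 18 {[(3S,6R)-3-[(2S,6S)-7-(benzyloxy)-6-methylheptan-2-yl]-6-methylcyclohex-1-en-1-yl]oxy}trimethylsilane, via lithium enolate 17 (not isolated)
Conditions: LiN(i-Pr)2, THF, −78 °C (ketone added to base); Me3SiCl, Et3N, −78 → 0 °C; non-aqueous work-up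
Reagents that add atoms: chlorotrimethylsilane, C[Si](C)(C)Cl
Why: Kinetic deprotonation at −78 °C removes a proton from the C4a methylene and not from the C1 methine, and O-silylation of enolate 17 should give the less substituted silyl enol ether (C4a=C8a) without touching C1.

Step 11
Reactants: 19 dimethyl 3-oxopentanedioate (dimethyl 1,3-acetonedicarboxylate)
Product: 20 dimethyl 2-diazo-3-oxopentanedioate
Conditions: 4-AcNHC6H4SO2N3 (1 equiv), Et3N, MeCN, 0 °C → rt
Reagents that add atoms: 4-acetamidobenzenesulfonyl azide, CC(=O)Nc1ccc(cc1)S(=O)(=O)N=[N+]=[N-]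
Why: Regitz diazo transfer to one active methylene of the β-keto diester, with a single equivalent of azide, should stop at the mono-diazo compound.

Step 12
Reactants: 20 dimethyl 2-diazo-3-oxopentanedioate
Product: 21 dimethyl 2-(benzyloxy)-3-oxopentanedioate (racemic)
Conditions: BnOH, Rh2(OAc)4 (cat.), CH2Cl2, reflux
Reagents that add atoms: benzyl alcohol, OCc1ccccc1
Why: Rhodium carbenoid O–H insertion of an α-diazo-β-keto ester into an alcohol should install the future C8 oxygen as its benzyl ether, and the new stereocentre is of no consequence because it becomes sp2 in the next step.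

Step 13
Reactants: 21 dimethyl 2-(benzyloxy)-3-oxopentanedioate
Product: 24 methyl 3-(benzyloxy)-4-hydroxy-2-oxo-2H-pyran-5-carboxylate, via enaminone 22 (not isolated), via hydroxymethylene diester 23 (not isolated)
Conditions: Me2NCH(OMe)2, toluene, rt; then 1 M HCl, THF, rt → 50 °C
Reagents that add atoms: N,N-dimethylformamide dimethyl acetal, COC(OC)N(C)C; water, O
Why: The formamide acetal can condense only at the C4 methylene because the benzyloxy-bearing carbon has a single hydrogen, acid hydrolysis of enaminone 22 gives hydroxymethylene compound 23, and its enol oxygen should lactonise onto the distal ester as in the cyclisation of 3,5-dioxo esters to 4-hydroxy-2-pyrones.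

Step 14
Reactants: 24 methyl 3-(benzyloxy)-4-hydroxy-2-oxo-2H-pyran-5-carboxylate
Product: 25 methyl 3-(benzyloxy)-4-methoxy-2-oxo-2H-pyran-5-carboxylate
Conditions: Me2SO4, K2CO3, acetone, reflux
Reagents that add atoms: dimethyl sulfate, COS(=O)(=O)OC
Why: O-alkylation of the vinylogous acid with a hard methylating agent and carbonate should give the 4-methoxy-2-pyrone, the usual outcome for 4-hydroxy-2-pyrones under these conditions.

Step 15
Reactants: 18 kinetic trimethylsilyl enol ether and 25 pyrone (in excess)
Product: 28 methyl (5R,8S)-4-(benzyloxy)-8-[(2S,6S)-7-(benzyloxy)-6-methylheptan-2-yl]-3-methoxy-5-methyl-5,6,7,8-tetrahydronaphthalene-2-carboxylate, via bridged lactone 26 (not isolated), via cyclohexadiene 27 (not isolated)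
Conditions: toluene, 160 °C, sealed tube; then TsOH (cat.), CH2Cl2, rt
Reagents that add atoms: none
Why: The electron-rich C4a of enol ether 18 attacks the electrophilic C6 of pyrone 25 (the β-carbon of its alkoxyacrylate unit) while the donor-substituted pyrone C3 bonds to the oxocarbenium-like C8a, an asynchronous inverse-electron-demand Diels–Alder reaction that gives bridged lactone 26; retro-[4+2] loss of CO2 gives diene 27, and 1,2-elimination of trimethylsilanol across C4a–C8a, finished by the acid, makes the benzene ring. The closest known reaction type is the benzannulation of 2-pyrone-5-carboxylates with enol ethers, ketene acetals or enamines, which also ends in CO2 extrusion and loss of the heteroatom group. The one ring closed, the benzene ring, forms by intermolecular [4+2] annulation in which C4a–C5 is made first and C8–C8a second, the second bond closing the six-membered ring onto the oxocarbenium carbon. No stereocentre is created, since the transient sp3 centres of 26 and 27 all become aromatic carbons, and C1, C4, C11 and C15 are spectators under neutral thermal conditions. The step needs regioselectivity only: the polarity of both partners pairs C4a with pyrone C6, and the kinetic origin of 18 fixes the double bond at C4a–C8a and keeps C1 from epimerising. The donor groups on the pyrone and the two branched carbons flanking the enol ether cost rate, which heat and an excess of 25 are meant to cover.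

Step 16
Reactants: 28 dibenzyl ether of the target
Product: 29 methyl (5R,8S)-4-hydroxy-8-[(2S,6S)-7-hydroxy-6-methylheptan-2-yl]-3-methoxy-5-methyl-5,6,7,8-tetrahydronaphthalene-2-carboxylate (CNP0398293.1)
Conditions: H2 (1 atm), Pd(OH)2/C, EtOAc/MeOH, rt
Reagents that add atoms: none
Why: Catalytic hydrogenolysis should cleave the aryl benzyl ether at C8 and the primary benzyl ether at C16 in one operation, leaving the methyl ester, the methyl ether, the arene and all four stereocentres untouched.

**Compound list**

1 | (R)-carvone | CC1=CC[C@H](CC1=O)C(C)=C | starting material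
2 | lithium (5R)-2-methyl-5-(prop-1-en-2-yl)cyclohex-1-en-1-olate (not isolated) | CC1=C(O[Li])C[C@@H](CC1)C(C)=C | intermediate
3 | (2R,5R)-2-methyl-5-(prop-1-en-2-yl)cyclohexan-1-one (trans-dihydrocarvone) | C[C@@H]1CC[C@H](CC1=O)C(C)=C | intermediate
4 | (6R,9R)-6-methyl-9-(prop-1-en-2-yl)-1,4-dioxaspiro[4.5]decane | C[C@@H]1CC[C@H](CC12OCCO2)C(C)=C | intermediate
5 | 2-{(2S)-2-[(6R,9R)-6-methyl-1,4-dioxaspiro[4.5]decan-9-yl]propyl}-4,4,5,5-tetramethyl-1,3,2-dioxaborolane | C[C@@H]1CC[C@H](CC12OCCO2)[C@@H](C)CB3OC(C)(C)C(C)(C)O3 | intermediate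
6 | methyl (R)-3-hydroxy-2-methylpropanoate (Roche ester) | COC(=O)[C@H](C)CO | starting material
7 | methyl (R)-3-(benzyloxy)-2-methylpropanoate | COC(=O)[C@H](C)COCc1ccccc1 | intermediate
8 | diisobutylaluminium hemiacetal of 7, hemiacetal carbon unassigned (not isolated) | COC(O[Al](CC(C)C)CC(C)C)[C@H](C)COCc1ccccc1 | intermediate
9 | (R)-3-(benzyloxy)-2-methylpropanal | O=C[C@H](C)COCc1ccccc1 | intermediate
10 | benzyl (2S,3E)-4-iodo-2-methylbut-3-en-1-yl ether | I/C=C/[C@H](C)COCc1ccccc1 | intermediate
11 | (E)-alkenyllithium from 10 (not isolated) | [Li]/C=C/[C@H](C)COCc1ccccc1 | intermediate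
12 | lithium alkenyl(alkyl) pinacol boronate from 5 and 11 (not isolated) | [Li+].C[C@@H]1CC[C@H](CC12OCCO2)[C@@H](C)C[B-]3(/C=C/[C@H](C)COCc4ccccc4)OC(C)(C)C(C)(C)O3 | intermediate
13 | β-iodoalkyl pinacol boronate, C13 and C14 unassigned (not isolated) | C[C@@H]1CC[C@H](CC12OCCO2)[C@@H](C)CC(B3OC(C)(C)C(C)(C)O3)C(I)[C@H](C)COCc4ccccc4 | intermediate
14 | (6R,9R)-9-[(2S,4Z,6S)-7-(benzyloxy)-6-methylhept-4-en-2-yl]-6-methyl-1,4-dioxaspiro[4.5]decane | C[C@@H]1CC[C@H](CC12OCCO2)[C@@H](C)C/C=C\[C@H](C)COCc3ccccc3 | intermediate
15 | (6R,9R)-9-[(2S,6S)-7-(benzyloxy)-6-methylheptan-2-yl]-6-methyl-1,4-dioxaspiro[4.5]decane | C[C@@H]1CC[C@H](CC12OCCO2)[C@@H](C)CCC[C@H](C)COCc3ccccc3 | intermediate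
16 | (2R,5R)-5-[(2S,6S)-7-(benzyloxy)-6-methylheptan-2-yl]-2-methylcyclohexan-1-one | C[C@@H]1CC[C@H](CC1=O)[C@@H](C)CCC[C@H](C)COCc2ccccc2 | intermediate
17 | kinetic lithium enolate of 16, double bond C4a=C8a (not isolated) | C1=C(O[Li])[C@H](C)CC[C@H]1[C@@H](C)CCC[C@H](C)COCc2ccccc2 | intermediate
18 | {[(3S,6R)-3-[(2S,6S)-7-(benzyloxy)-6-methylheptan-2-yl]-6-methylcyclohex-1-en-1-yl]oxy}trimethylsilane | C1=C(O[Si](C)(C)C)[C@H](C)CC[C@H]1[C@@H](C)CCC[C@H](C)COCc2ccccc2 | intermediate
19 | dimethyl 3-oxopentanedioate (dimethyl 1,3-acetonedicarboxylate) | COC(=O)CC(=O)CC(=O)OC | starting material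
20 | dimethyl 2-diazo-3-oxopentanedioate | COC(=O)CC(=O)C(=[N+]=[N-])C(=O)OC | intermediate
21 | dimethyl 2-(benzyloxy)-3-oxopentanedioate (racemic) | COC(=O)CC(=O)C(OCc1ccccc1)C(=O)OC | intermediate
22 | dimethyl 2-(benzyloxy)-4-[(dimethylamino)methylidene]-3-oxopentanedioate (not isolated) | COC(=O)C(OCc1ccccc1)C(=O)C(=CN(C)C)C(=O)OC | intermediate
23 | dimethyl 2-(benzyloxy)-4-(hydroxymethylidene)-3-oxopentanedioate (not isolated) | COC(=O)C(OCc1ccccc1)C(=O)C(=CO)C(=O)OC | intermediate
24 | methyl 3-(benzyloxy)-4-hydroxy-2-oxo-2H-pyran-5-carboxylate | O=C1OC=C(C(=O)OC)C(O)=C1OCc1ccccc1 | intermediate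
25 | methyl 3-(benzyloxy)-4-methoxy-2-oxo-2H-pyran-5-carboxylate | O=C1OC=C(C(=O)OC)C(OC)=C1OCc1ccccc1 | intermediate
26 | bridged lactone [4+2] adduct of 18 and 25 (2-oxabicyclo[2.2.2]oct-5-en-3-one fused to ring B; new centres unassigned; not isolated) | O=C1OC2C(C(=O)OC)=C(OC)C1(OCc3ccccc3)C4(O[Si](C)(C)C)[C@H](C)CC[C@@H]([C@@H](C)CCC[C@H](C)COCc5ccccc5)C24 | intermediate
27 | cyclohexadiene after loss of CO2, C4a–H and C8a–OSiMe3 still in place (new centres unassigned; not isolated) | COC(=O)C1=CC2[C@H]([C@@H](C)CCC[C@H](C)COCc3ccccc3)CC[C@@H](C)C2(O[Si](C)(C)C)C(OCc4ccccc4)=C1OC | intermediate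
28 | methyl (5R,8S)-4-(benzyloxy)-8-[(2S,6S)-7-(benzyloxy)-6-methylheptan-2-yl]-3-methoxy-5-methyl-5,6,7,8-tetrahydronaphthalene-2-carboxylate | COC(=O)c1cc2c(c(OCc3ccccc3)c1OC)[C@H](C)CC[C@H]2[C@@H](C)CCC[C@H](C)COCc4ccccc4 | intermediate
29 | methyl (5R,8S)-4-hydroxy-8-[(2S,6S)-7-hydroxy-6-methylheptan-2-yl]-3-methoxy-5-methyl-5,6,7,8-tetrahydronaphthalene-2-carboxylate (CNP0398293.1) | COC(=O)c1cc2c(c(O)c1OC)[C@H](C)CC[C@H]2[C@@H](C)CCC[C@H](C)CO | target

**Step count**

Total: 16 steps. Longest linear sequence: 9 steps (1, 2, 3, 7, 8, 9, 10, 15, 16 from (R)-carvone; the Roche-ester branch 4, 5, 6, 7, 8, 9, 10, 15, 16 is equally long).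

**Steps most likely to fail**

Step 15. The cycloaddition may be too slow, because the pyrone carries two donor oxygens and the enol ether is flanked by two branched carbons. Enol ether 18 could then lose its silyl group or shift its double bond before it reacts, and regiocontrol and the C1 configuration would suffer. The fallback builds the arene by condensation and sets out from ketone 16. Formylation at C4a (HCO2Et, NaH, THF) should give the 2-(hydroxymethylene) ketone F1. Condensation of F1 with commercial methyl 4-(benzyloxy)-3-oxobutanoate (NaOMe, MeOH, heat) is a [3+3] benzannulation: the active methylene of the keto ester condenses with the formyl carbon (C5–C6) and its benzyloxy-bearing methylene with the ring ketone (C8–C8a), which should give the C7 phenol F2. O-Methylation (MeI, K2CO3, DMF) then gives 28, where the route is rejoined.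

Step 3. Facial selectivity at C11 may be poor, which would give C11 epimers that can hardly be separated at any later stage. The fallback sets C11 by asymmetric conjugate reduction and sets out from 4 and 7.
- Ozonolysis of 4 (O3, CH2Cl2/MeOH, −78 °C; Me2S) should give the methyl ketone F3.
- Horner–Wadsworth–Emmons olefination (triethyl phosphonoacetate, NaH, THF) should give the (E)-enoate F4.
- Ligand-controlled copper hydride 1,4-reduction (Cu(OAc)2, p-Tol-BINAP of the appropriate antipode, polymethylhydrosiloxane, t-BuOH, toluene) should give the 11S ester F5, whose ester carbon is C13.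
- i-Bu2AlH at −78 °C should give the aldehyde F6.
- For the C14–C16 unit, LiAlH4 reduction of 7 gives the alcohol F7, I2/PPh3/imidazole gives the iodide F8, and PPh3 in refluxing MeCN gives the phosphonium salt F9.
- Wittig reaction of the ylide from F9 (NaN(SiMe3)2, THF, −78 °C) with F6 should give the Z alkene 14, where the route is rejoined.

Step 13. Lactonisation onto the hindered, benzyloxy-bearing ester may be incomplete, or the aqueous acid may strip the formyl carbon by retro-Claisen cleavage. The fallback closes the ring before the C3 oxygen is introduced and sets out from 19. Heating 19 with HC(OEt)3 and Ac2O (120 °C) should give the ethoxymethylidene diester F10, and aqueous HCl should close it to the parent hydroxypyrone F11. Diazo transfer at C3 (4-acetamidobenzenesulfonyl azide, Et3N, MeCN) should give the 3-diazo-2,4-dione F12, and Rh2(OAc)4-catalysed O–H insertion into benzyl alcohol gives 24, where the route is rejoined.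

**Further compounds**

F1 | step 15 | (3S,6R)-3-[(2S,6S)-7-(benzyloxy)-6-methylheptan-2-yl]-2-(hydroxymethylidene)-6-methylcyclohexan-1-one | OC=C1C(=O)[C@H](C)CC[C@H]1[C@@H](C)CCC[C@H](C)COCc2ccccc2
F2 | step 15 | methyl (5R,8S)-4-(benzyloxy)-8-[(2S,6S)-7-(benzyloxy)-6-methylheptan-2-yl]-3-hydroxy-5-methyl-5,6,7,8-tetrahydronaphthalene-2-carboxylate | COC(=O)c1cc2c(c(OCc3ccccc3)c1O)[C@H](C)CC[C@H]2[C@@H](C)CCC[C@H](C)COCc4ccccc4
F3 | step 3 | 1-[(6R,9R)-6-methyl-1,4-dioxaspiro[4.5]decan-9-yl]ethan-1-one | C[C@@H]1CC[C@H](CC12OCCO2)C(C)=O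
F4 | step 3 | ethyl (2E)-3-[(6R,9R)-6-methyl-1,4-dioxaspiro[4.5]decan-9-yl]but-2-enoate | C[C@@H]1CC[C@H](CC12OCCO2)/C(C)=C/C(=O)OCC
F5 | step 3 | ethyl (3S)-3-[(6R,9R)-6-methyl-1,4-dioxaspiro[4.5]decan-9-yl]butanoate | C[C@@H]1CC[C@H](CC12OCCO2)[C@@H](C)CC(=O)OCC
F6 | step 3 | (3S)-3-[(6R,9R)-6-methyl-1,4-dioxaspiro[4.5]decan-9-yl]butanal | C[C@@H]1CC[C@H](CC12OCCO2)[C@@H](C)CC=O
F7 | step 3 | (S)-3-(benzyloxy)-2-methylpropan-1-ol | OC[C@H](C)COCc1ccccc1
F8 | step 3 | benzyl (R)-3-iodo-2-methylpropyl ether | IC[C@H](C)COCc1ccccc1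
F9 | step 3 | [(2R)-3-(benzyloxy)-2-methylpropyl]triphenylphosphonium iodide | [I-].c1ccccc1[P+](c1ccccc1)(c1ccccc1)C[C@H](C)COCc1ccccc1
F10 | step 13 | dimethyl 2-(ethoxymethylidene)-3-oxopentanedioate | CCOC=C(C(=O)OC)C(=O)CC(=O)OC
F11 | step 13 | methyl 4-hydroxy-2-oxo-2H-pyran-5-carboxylate | O=C1C=C(O)C(C(=O)OC)=CO1
F12 | step 13 | methyl 3-diazo-2,4-dioxo-3,4-dihydro-2H-pyran-5-carboxylate | O=C1OC=C(C(=O)OC)C(=O)C1=[N+]=[N-]
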